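**Retrosynthetic overview**

- The strategy rests on one feature: the target is the mono-ketone of a C2-symmetric anti-heptane-3,5-diol. The chain C1–C7 carries the same 4-hydroxy-3-methoxyphenyl ring at C1 and at C7, with C3 as the carbonyl and C5 as the (S)-carbinol. In the diol the two hydroxyls are exchanged by the C2 axis through C4, so the two ends never have to be told apart.
- Endgame disconnection: the C3 ketone goes back to a C3 carbinol (the equivalent C5 hydroxyl held as a TBS ether) and the phenols to benzyl ethers, giving the (3S,5S)-bis(benzyl ether) diol.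
- Key disconnection: C1–C2 and C6–C7 of that diol are cut together, giving (2R,4R)-1,2:4,5-diepoxypentane (C2–C6 with both stereocentres) and two equivalents of 4-(benzyloxy)-3-methoxybenzylmagnesium chloride, joined under Cu(I) catalysis.
- The diepoxide comes from 1,5-dichloropentane-2,4-dione by Ru–BINAP hydrogenation and base closure; the Grignard reagent comes from O-benzylvanillin by reduction, chlorination and magnesium insertion.
- Ring order: both benzene rings are bought; the two oxiranes are closed in step 2 and both are opened in step 6; the target chain itself is acyclic.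

Key step: step 6

Remark: the facial sense of the Ru–BINAP reduction is assigned by analogy with 4-chloro-3-oxobutanoates, where (S)-BINAP gives the (R)-chlorohydrin. The sign of rotation of diol 2 would be checked and the antipodal ligand used if the sense were reversed. Dione 1 is taken as a catalogue chemical.

**Route**

Step 1
Reactants: 1 1,5-dichloropentane-2,4-dione
Product: 2 (2R,4R)-1,5-dichloropentane-2,4-diol
Conditions: H2 (80 bar), [RuCl2((S)-BINAP)]2·NEt3 (0.2 mol %), MeOH, 80 °C; recrystallisation
Reagents that add atoms: none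
Why: Noyori asymmetric hydrogenation of a β-diketone, in which each C=O is reduced inside a ruthenium chelate so that the ligand sets both new carbinol centres (C2 and C4) to give the anti (2R,4R) diol, the minor meso isomer and residual enantiomer being removed by recrystallisation.

Step 2
Reactants: 2 (2R,4R)-1,5-dichloropentane-2,4-diol
Product: 3 (2R,4R)-1,2:4,5-diepoxypentane
Conditions: KOH (powdered, 4 equiv), Et2O, 0 °C → rt; careful distillation
Reagents that add atoms: none
Why: Double intramolecular Williamson etherification (3-exo-tet) in which each alkoxide displaces the neighbouring primary chloride, so the carbinol carbons are not touched and the (2R,4R) configuration passes into both oxiranes.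

Step 3
Reactants: 4 4-(benzyloxy)-3-methoxybenzaldehyde
Product: 5 [4-(benzyloxy)-3-methoxyphenyl]methanol
Conditions: NaBH4, MeOH/THF, 0 °C
Reagents that add atoms: none
Why: Borohydride reduction of an aryl aldehyde to the benzylic alcohol, to which the benzyl and methyl ethers are inert.

Step 4
Reactants: 5 [4-(benzyloxy)-3-methoxyphenyl]methanol
Product: 6 1-(benzyloxy)-4-(chloromethyl)-2-methoxybenzene
Conditions: SOCl2 (1.2 equiv), CH2Cl2, 0 °C → rt; used promptly
Reagents that add atoms: thionyl chloride, O=S(Cl)Cl
Why: Deoxychlorination of an electron-rich benzylic alcohol through its chlorosulfite, fast at 0 °C where the aryl ethers are stable to the HCl formed.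

Step 5
Reactants: 6 1-(benzyloxy)-4-(chloromethyl)-2-methoxybenzene
Product: 7 4-(benzyloxy)-3-methoxybenzylmagnesium chloride (titrated THF solution, used directly)
Conditions: Mg turnings (3 equiv, BrCH2CH2Br-activated), THF, 0 °C, slow addition of dilute 6 (0.3 M); titration
Reagents that add atoms: magnesium, [Mg]
Why: Grignard formation by oxidative insertion of magnesium into the benzylic C–Cl bond, with slow addition of dilute chloride to excess activated metal at low temperature keeping the halide concentration low and so limiting Wurtz homocoupling.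

Step 6
Reactants: 3 (2R,4R)-1,2:4,5-diepoxypentane; 7 4-(benzyloxy)-3-methoxybenzylmagnesium chloride
Product: 9 (3S,5S)-1,7-bis[4-(benzyloxy)-3-methoxyphenyl]heptane-3,5-diol, via mono-opened epoxy alkoxide 8 (not isolated)
Conditions: 7 (2.6 equiv), CuI (10 mol %), THF, −40 → 0 °C; sat. aq. NH4Cl
Reagents that add atoms: none
Why: Cu(I) takes the benzyl group from 7 to form a benzylic cuprate that attacks the unsubstituted CH2 of a magnesium-activated oxirane by SN2 (formally oxidative addition to a Cu(III) alkyl, then reductive elimination), which forms C1–C2 and gives epoxy alkoxide 8, and the same event at the second oxirane forms C6–C7. The closest known reaction type is the copper-catalysed opening of terminal epoxides by Grignard reagents, including two-directional opening of this diepoxide to anti-1,3-diols. No ring is closed and no stereocentre is created: both C–O carbons are spectators of an attack at the adjacent CH2, so the (2R,4R) centres of 3 appear unchanged in space as the 3S,5S centres of 9, the descriptor changing only because the inner chain carbon now outranks the former oxirane CH2. The step needs terminal rather than internal attack, which the steric bias of a monosubstituted oxirane towards a soft copper nucleophile secures, and attack through the benzylic carbon rather than the ring ortho carbon, which copper catalysis at low temperature favours. Catalytic copper and low temperature should also keep chloride opening to a chlorohydrin and 5-endo closure of alkoxide 8 onto its own oxirane in the background.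

Step 7
Reactants: 9 (3S,5S)-1,7-bis[4-(benzyloxy)-3-methoxyphenyl]heptane-3,5-diol
Product: 10 (3S,5S)-1,7-bis[4-(benzyloxy)-3-methoxyphenyl]-5-[(tert-butyldimethylsilyl)oxy]heptan-3-ol
Conditions: TBSCl (1.0 equiv), imidazole (2 equiv), DMF, 0 °C → rt; recovered 9 resubmitted
Reagents that add atoms: tert-butyldimethylsilyl chloride, CC(C)(C)[Si](C)(C)Cl
Why: Silylation of a secondary alcohol under Corey conditions, in which the two hydroxyls are homotopic through the C2 axis so that either one gives the same mono-ether and only the degree of silylation has to be controlled by limiting the reagent.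

Step 8
Reactants: 10 (3S,5S)-1,7-bis[4-(benzyloxy)-3-methoxyphenyl]-5-[(tert-butyldimethylsilyl)oxy]heptan-3-ol
Product: 11 (5S)-1,7-bis[4-(benzyloxy)-3-methoxyphenyl]-5-[(tert-butyldimethylsilyl)oxy]heptan-3-one
Conditions: Dess–Martin periodinane (1.3 equiv), NaHCO3, CH2Cl2, 0 °C → rt
Reagents that add atoms: none
Why: Dess–Martin oxidation of the free secondary alcohol to the ketone under buffered conditions, with the silyl ether preventing over-oxidation to the 1,3-diketone and leaving the C5 centre untouched.

Step 9
Reactants: 11 (5S)-1,7-bis[4-(benzyloxy)-3-methoxyphenyl]-5-[(tert-butyldimethylsilyl)oxy]heptan-3-one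
Product: 12 (5S)-1,7-bis[4-(benzyloxy)-3-methoxyphenyl]-5-hydroxyheptan-3-one
Conditions: HF·pyridine, THF/pyridine, 0 °C → rt
Reagents that add atoms: none
Why: Fluoride cleavage of the Si–O bond under mildly acidic conditions, which avoids the E1cB elimination and retro-aldol pathways that a basic fluoride source could open on a β-silyloxy ketone.

Step 10
Reactants: 12 (5S)-1,7-bis[4-(benzyloxy)-3-methoxyphenyl]-5-hydroxyheptan-3-one
Product: 13 (5S)-5-hydroxy-1,7-bis(4-hydroxy-3-methoxyphenyl)heptan-3-one
Conditions: H2 (1 atm), 10% Pd/C, EtOAc/EtOH, rt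
Reagents that add atoms: none
Why: Catalytic hydrogenolysis of the two aryl benzyl ethers under neutral conditions, which should leave the aliphatic ketone, the secondary alcohol and the C5 configuration unchanged because the molecule has no other benzylic C–O bond.

**Compound list**

1 | 1,5-dichloropentane-2,4-dione | ClCC(=O)CC(=O)CCl | starting material
2 | (2R,4R)-1,5-dichloropentane-2,4-diol | ClC[C@H](O)C[C@@H](O)CCl | intermediate
3 | (2R,4R)-1,2:4,5-diepoxypentane | C1O[C@@H]1C[C@@H]1CO1 | intermediate
4 | 4-(benzyloxy)-3-methoxybenzaldehyde | COc1cc(C=O)ccc1OCc1ccccc1 | starting material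
5 | [4-(benzyloxy)-3-methoxyphenyl]methanol | COc1cc(CO)ccc1OCc1ccccc1 | intermediate
6 | 1-(benzyloxy)-4-(chloromethyl)-2-methoxybenzene | COc1cc(CCl)ccc1OCc1ccccc1 | intermediate
7 | 4-(benzyloxy)-3-methoxybenzylmagnesium chloride | COc1cc(C[Mg]Cl)ccc1OCc1ccccc1 | intermediate
8 | chloromagnesium (2S)-4-[4-(benzyloxy)-3-methoxyphenyl]-1-[(2R)-oxiran-2-yl]butan-2-olate (mono-opened epoxy alkoxide) | COc1cc(CC[C@H](O[Mg]Cl)C[C@@H]2CO2)ccc1OCc1ccccc1 | intermediate (not isolated)
9 | (3S,5S)-1,7-bis[4-(benzyloxy)-3-methoxyphenyl]heptane-3,5-diol | COc1cc(CC[C@H](O)C[C@@H](O)CCc2ccc(OCc3ccccc3)c(OC)c2)ccc1OCc1ccccc1 | intermediate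
10 | (3S,5S)-1,7-bis[4-(benzyloxy)-3-methoxyphenyl]-5-[(tert-butyldimethylsilyl)oxy]heptan-3-ol | COc1cc(CC[C@H](O)C[C@@H](O[Si](C)(C)C(C)(C)C)CCc2ccc(OCc3ccccc3)c(OC)c2)ccc1OCc1ccccc1 | intermediate
11 | (5S)-1,7-bis[4-(benzyloxy)-3-methoxyphenyl]-5-[(tert-butyldimethylsilyl)oxy]heptan-3-one | COc1cc(CCC(=O)C[C@@H](O[Si](C)(C)C(C)(C)C)CCc2ccc(OCc3ccccc3)c(OC)c2)ccc1OCc1ccccc1 | intermediate
12 | (5S)-1,7-bis[4-(benzyloxy)-3-methoxyphenyl]-5-hydroxyheptan-3-one | COc1cc(CCC(=O)C[C@@H](O)CCc2ccc(OCc3ccccc3)c(OC)c2)ccc1OCc1ccccc1 | intermediate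
13 | (5S)-5-hydroxy-1,7-bis(4-hydroxy-3-methoxyphenyl)heptan-3-one | COc1cc(CCC(=O)C[C@@H](O)CCc2ccc(O)c(OC)c2)ccc1O | target

**Step count**

Total: 10 steps. Longest linear sequence: 8 steps (steps 3–10, from aldehyde 4); the diepoxide branch (steps 1–2) joins at step 6.

**Steps most likely to fail**

Step 6. The oxiranes may be opened by chloride from the Schlenk equilibrium instead of by carbon, the ambident benzylic nucleophile may attack through its ring ortho carbon, or the reaction may stall after the first opening. The fallback sets out from aldehyde 4 and diepoxide 3 and comes back at diol 9. Aldehyde 4 would be condensed with propane-1,3-dithiol (BF3·OEt2, CH2Cl2) to 2-[4-(benzyloxy)-3-methoxyphenyl]-1,3-dithiane F1. Its 2-lithio derivative (n-BuLi, THF, −30 °C) should open both oxiranes of 3 at the CH2 termini without copper to give (2R,4R)-1,5-bis{2-[4-(benzyloxy)-3-methoxyphenyl]-1,3-dithian-2-yl}pentane-2,4-diol F2, which has the same spatial arrangement as 9, the descriptor changing because the dithiane-bearing branch outranks the inner chain. Reductive desulfurisation with nickel boride (NiCl2·6H2O, NaBH4, MeOH/THF), chosen over active Raney nickel to spare the benzyl ethers, would then give 9.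

Step 5. Wurtz-type homocoupling of the electron-rich benzylic chloride with the Grignard reagent as it forms may drain the titre below what the double opening needs. The fallback sets out from chloride 6 and diepoxide 3 and comes back at diol 9. Chloride 6 with sodium benzenesulfinate (DMF, rt) would give 1-(benzyloxy)-2-methoxy-4-[(phenylsulfonyl)methyl]benzene F3. Its α-sulfonyl carbanion (n-BuLi, THF, −78 °C; then 3, BF3·OEt2) should open both oxiranes to (3R,5R)-1,7-bis[4-(benzyloxy)-3-methoxyphenyl]-1,7-bis(phenylsulfonyl)heptane-3,5-diol F4, formed as a C1/C7 epimer mixture that is of no consequence, with the C3/C5 arrangement of 9 and descriptors changed only by priority. Reductive desulfonylation (Na/Hg, Na2HPO4, MeOH, −20 °C) would give 9.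

Step 7. Silylation cannot distinguish the first from the second hydroxyl beyond statistics, so over-silylation and recovered diol may limit throughput. The fallback sets out from diol 9 and comes back at target 13, bypassing 10–12. Diol 9 with benzaldehyde dimethyl acetal (CSA cat., CH2Cl2) would give (4S,6S)-4,6-bis{2-[4-(benzyloxy)-3-methoxyphenyl]ethyl}-2-phenyl-1,3-dioxane F5, in which the acetal carbon is not a stereocentre because its two ring branches are identical. Reductive opening with DIBAL-H (CH2Cl2, 0 °C), where cleavage of either C–O bond leads to the same product, would give (3S,5S)-5-(benzyloxy)-1,7-bis[4-(benzyloxy)-3-methoxyphenyl]heptan-3-ol F6. Dess–Martin oxidation would give (5S)-5-(benzyloxy)-1,7-bis[4-(benzyloxy)-3-methoxyphenyl]heptan-3-one F7, and hydrogenolysis of all three benzyl ethers (H2, Pd(OH)2/C, EtOAc/EtOH) would give 13.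

**Further compounds**

F1 | step 6 | 2-[4-(benzyloxy)-3-methoxyphenyl]-1,3-dithiane | COc1cc(C2SCCCS2)ccc1OCc1ccccc1
F2 | step 6 | (2R,4R)-1,5-bis{2-[4-(benzyloxy)-3-methoxyphenyl]-1,3-dithian-2-yl}pentane-2,4-diol | COc1cc(C2(C[C@H](O)C[C@@H](O)CC3(c4ccc(OCc5ccccc5)c(OC)c4)SCCCS3)SCCCS2)ccc1OCc1ccccc1
F3 | step 5 | 1-(benzyloxy)-2-methoxy-4-[(phenylsulfonyl)methyl]benzene | COc1cc(CS(=O)(=O)c2ccccc2)ccc1OCc1ccccc1
F4 | step 5 | (3R,5R)-1,7-bis[4-(benzyloxy)-3-methoxyphenyl]-1,7-bis(phenylsulfonyl)heptane-3,5-diol | COc1cc(C(C[C@H](O)C[C@@H](O)CC(c2ccc(OCc3ccccc3)c(OC)c2)S(=O)(=O)c2ccccc2)S(=O)(=O)c2ccccc2)ccc1OCc1ccccc1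
F5 | step 7 | (4S,6S)-4,6-bis{2-[4-(benzyloxy)-3-methoxyphenyl]ethyl}-2-phenyl-1,3-dioxane | COc1cc(CC[C@H]2C[C@H](CCc3ccc(OCc4ccccc4)c(OC)c3)OC(c3ccccc3)O2)ccc1OCc1ccccc1
F6 | step 7 | (3S,5S)-5-(benzyloxy)-1,7-bis[4-(benzyloxy)-3-methoxyphenyl]heptan-3-ol | COc1cc(CC[C@H](O)C[C@@H](OCc2ccccc2)CCc2ccc(OCc3ccccc3)c(OC)c2)ccc1OCc1ccccc1
F7 | step 7 | (5S)-5-(benzyloxy)-1,7-bis[4-(benzyloxy)-3-methoxyphenyl]heptan-3-one | COc1cc(CCC(=O)C[C@@H](OCc2ccccc2)CCc2ccc(OCc3ccccc3)c(OC)c2)ccc1OCc1ccccc1
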